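## Structural features

- The target 12 has two benzene rings joined only by one ether oxygen. Ring A carries the bridging O at C1, OMe at C2, and Br at C4 and C6. Ring B carries the bridging O at C1', OH at C2', and Br at C4' and C6'. There is no stereocentre and no further ring.
- Each ring is a 3,5-dibromocatechol unit linked through the oxygen that sits next to bromine. The ether is therefore tetra-ortho-substituted (Br/OMe on ring A, Br/OH on ring B), and the molecule is C2-symmetric apart from one methyl group.
- In both rings the bromines are ortho and para to the bridging oxygen but meta to OMe or OH. Electrophilic bromination of a finished 2-aryloxyphenol or 2-aryloxyanisole would follow the stronger donors OH/OMe to the wrong carbons, so the pattern must come in with the building blocks.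
- The fragile groups are the four C–Br bonds (low-valent copper, palladium and nickel, organolithiums, reducing metals, hydrogenolysis). The free phenol next to the ether is also sensitive (oxidation, base-induced Smiles-type aryl migration).
- The real difficulty is the aryl–O–aryl bond between two electron-poor, di-ortho-substituted partners. It must be made without touching any C–Br bond while securing the meta relation between Br and OH in ring B.
- The key step exploits this feature: the chain C6'(Br)–C5'(H)–C4'(Br)–C3'(H) of ring B matches C3–C6 of 3,5-dibromo-2-pyrone atom for atom. The remaining pair C1'(OAr)–C2'(OH) is a vicinally dioxygenated two-carbon unit.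
- In one sentence: ring B is built onto an alkene that already carries the oxygen of ring A, by a Diels–Alder reaction, loss of CO2 and loss of aryloxide between 3,5-dibromo-2-pyrone and a 1,1-bis(aryloxy)-2-silyloxyethene.

## Logic of the disconnections

**12 ⇒ 11.** The O–H at C2' is traced back to an O–Si bond. The oxygen at C2' enters the key step as a silyl enol ether. The silyl group also keeps the product neutral, so it can be separated from the acidic co-product 2. Nothing is gained in the skeleton. The forward step must remove silicon without strong base, so that no phenoxide sits next to the ether.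

**11 ⇒ 6 + 8 (key).**
- Bonds cut: C1'–C6' and C2'–C3' of ring B. In the same retrosynthetic move a second aryloxy group goes back on C1', a hydrogen goes back on C2', and a C(=O)–O bridge is restored between C6' and C3'.
- Reason: C3'–C6' with both bromines is a ready-made diene, and C1'–C2' is a trioxygenated alkene.
- Gain: the tetra-ortho-substituted diaryl ether becomes an acetal-type C–O bond, and the meta-Br/OH pattern of ring B is fixed by the diene rather than by directing effects.
- Demand: the acetal carbon of 6 must bond to the brominated diene terminus of 8, and aromatisation must keep one aryloxy group. Two identical aryloxy groups guarantee the second point. One equivalent of 2 is returned.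

**6 ⇒ 5.** The O–Si bond and the C1'=C2' π bond are cut, taking the enol silane back to the aldehyde. This leaves a plain carbonyl compound. The forward step must enolise a hindered α-C–H. There is no E/Z question, because C1' bears two identical groups.

**5 ⇒ 4.** C2' is raised from the aldehyde to the ester level. The ester is the form in which the two-carbon unit is available as a gem-dihalide. The forward step is a partial reduction that must stop at the aldehyde and spare C–Br.

**4 ⇒ 2 (twice) + 3.** Both C1'–O bonds are cut. They are made at an sp3 carbon by substitution, where an ortho-disubstituted phenoxide only has to reach a small electrophile. The whole ether problem becomes an alkylation. The demand is that the second substitution proceeds at a carbon that already carries one bulky aryloxy group.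

**2 ⇒ 1.** C6–Br is cut back to C–H, and C4–Br is cut back to C–CO2H. The carboxyl group marks the position para to OH, and the only open position activated by OH is the ortho one. Both bromines therefore end up meta to OMe without ambiguity. The forward step must achieve clean ipso-substitution with loss of the carboxyl group.

**8 ⇒ 7.** C3–Br is cut back to C–H, and C5–Br is cut back to C–CO2H. The same logic as for 2 places the two bromines 1,3 on the pyrone.

## Other disconnections considered

**Alternative 1:** (the first that comes to mind) The bridging O–C1' bond is cut.
- Forward: nucleophilic aromatic substitution of the phenoxide of 2 on 3,5-dibromo-2-fluorobenzaldehyde A1 gives 3,5-dibromo-2-(2,4-dibromo-6-methoxyphenoxy)benzaldehyde A2. Baeyer–Villiger oxidation and hydrolysis then give 12. An Ullmann coupling is the metal-catalysed variant.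
- Ground:
  - The bond would be formed at the most congested sp2 carbon. A weak, di-ortho-substituted nucleophile would be wedged between Br and CHO in the anionic σ-adduct.
  - In the oxidation the migrating aryl carbon has two meta-bromines, so hydride migration to the acid should compete.
  - Monovalent copper or zerovalent palladium cannot distinguish the intended C–X bond from four C–Br bonds.
  - The plan is shorter on paper, but it places all the risk on the hindered bond that the chosen plan makes at sp3 carbon. It is kept as the fallback.

**Alternative 2:** C2–O and C2'–O are cut, and C2 and C2' are reconnected through one carbonyl carbon.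
- Forward: 9H-xanthen-9-one A3 is brominated. Ring oxygen and carbonyl direct to the same carbons, giving 2,4,5,7-tetrabromo-9H-xanthen-9-one A4. Baeyer–Villiger ring expansion gives 2,4,6,8-tetrabromo-11H-dibenzo[b,e][1,4]dioxepin-11-one A5. Ring opening with methanol, O-methylation, adjustment of the ester to A2 and a second aryl migration follow.
- Ground:
  - The ether is bought and the bromine pattern is matched.
  - However, the carbonyl of A4 is a vinylogous carbonate and should resist addition of a peracid.
  - The migrating aryl groups are deactivated by two meta-bromines.
  - The one-carbon bridge can only be removed in two separate migrations with redox steps in between.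
  - The key step therefore settles only half of the problem, and by a doubtful reaction.

**Alternative 3:** The bridging O–C1' bond is cut in the radical sense, as an oxidative coupling of two phenols that copies a presumed biosynthesis.
- Forward: anodic cross-coupling of 2 with 3,5-dibromophenol A6 gives 3,5-dibromo-6-(2,4-dibromo-6-methoxyphenoxy)cyclohexa-2,4-dien-1-one A7, which would tautomerise to 12.
- Ground:
  - This is a single step, but nothing in the substrates controls it.
  - Compound 2 and the product 12 should be oxidised more easily than A6, so homo-coupling and over-oxidation are favoured.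
  - A6 offers C2, C4 and C6 as well as its own oxygen.
  - The blocked ortho and para carbons of 2 invite ipso-attack with loss of bromine.

Key step: step 6

Remark: 12 is achiral. Compounds 9 and 10 are transient racemates whose stereocentres vanish on aromatisation, so no stereodescriptor is needed anywhere in the route.

## Steps

Step 1
Reactants: 1 vanillic acid (4-hydroxy-3-methoxybenzoic acid)
Product: 2 2,4-dibromo-6-methoxyphenol
Conditions: Br2 (2.1 equiv), AcOH–H2O, rt → 50 °C; aq. NaHSO3
Reagents that add atoms: bromine, BrBr
Why: Electrophilic bromination at the only open position ortho to OH (meta to CO2H), then ipso-attack para to OH with loss of CO2 (bromodecarboxylation of a 4-hydroxybenzoic acid). The carboxyl group marks the para position, so both bromines should end up ortho/para to OH and meta to OMe.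

Step 2
Reactants: 2 2,4-dibromo-6-methoxyphenol (2.1 equiv); 3 methyl dichloroacetate
Product: 4 methyl 2,2-bis(2,4-dibromo-6-methoxyphenoxy)acetate
Conditions: K2CO3 (2.5 equiv), NaI (cat.), DMF, 90 °C
Reagents that add atoms: none
Why: Twofold Williamson-type substitution of a gem-dihaloacetate, the standard entry to bis(aryloxy)acetates. The first displacement is activated by the ester, and the second by the α-aryloxy group (α-halo ether). No metal or strong base touches the C–Br bonds.

Step 3
Reactants: 4 methyl 2,2-bis(2,4-dibromo-6-methoxyphenoxy)acetate
Product: 5 2,2-bis(2,4-dibromo-6-methoxyphenoxy)acetaldehyde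
Conditions: i-Bu2AlH (1.1 equiv), CH2Cl2, −78 °C; MeOH, then aq. potassium sodium tartrate
Reagents that add atoms: none
Why: Partial reduction of an ester. The two electron-withdrawing α-aryloxy groups should stabilise the tetrahedral aluminium alkoxide until the quench, so the reduction stops at the aldehyde. Aryl bromides and aryl ethers are inert at this temperature.

Step 4
Reactants: 5 2,2-bis(2,4-dibromo-6-methoxyphenoxy)acetaldehyde
Product: 6 {[2,2-bis(2,4-dibromo-6-methoxyphenoxy)ethenyl]oxy}(tert-butyl)dimethylsilane
Conditions: TBSOTf (1.3 equiv), Et3N (2 equiv), CH2Cl2, 0 °C → rt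
Reagents that add atoms: tert-butyldimethylsilyl trifluoromethanesulfonate, CC(C)(C)[Si](C)(C)OS(=O)(=O)C(F)(F)F
Why: Soft enolisation of an aldehyde to its silyl enol ether. The α-C–H is acidified by two aryloxy groups and there is only one enolisable position. The two groups on the acetal carbon are identical, so no alkene isomers can arise.

Step 5
Reactants: 7 coumalic acid (2-oxo-2H-pyran-5-carboxylic acid)
Product: 8 3,5-dibromo-2H-pyran-2-one
Conditions: NBS (2.5 equiv), n-Bu4NBr (cat.), CHCl3, 50 °C
Reagents that add atoms: N-bromosuccinimide, O=C1CCC(=O)N1Br
Why: Known bromodecarboxylation of coumalic acid at C5 combined with electrophilic bromination at C3, the two carbons activated by the ring oxygen. This places the two bromines 1,3 on the future diene.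

Step 6
Reactants: 6 {[2,2-bis(2,4-dibromo-6-methoxyphenoxy)ethenyl]oxy}(tert-butyl)dimethylsilane; 8 3,5-dibromo-2H-pyran-2-one (1.5 equiv)
Product: 11 tert-butyl[3,5-dibromo-2-(2,4-dibromo-6-methoxyphenoxy)phenoxy]dimethylsilane, via bicyclic lactone 9 (not isolated), via cyclohexadienone ketal 10 (not isolated)
Conditions: mesitylene, sealed tube, Ar, 120 → 160 °C; aq. Na2CO3 wash (returns 2)
Reagents that add atoms: none
Why: Inverse-electron-demand Diels–Alder reaction of a 2-pyrone with a ketene acetal, followed by cycloreversion of CO2 and β-elimination; this reaction type is known as the phenol- and catechol-ether annulation of 2-pyrones with 1,1-di- and 1,1,2-trialkoxyethenes, and its first stage is known from cycloadditions of 8 with enol ethers and silyl enol ethers. The diene C3=C4–C5=C6 of 8 has its LUMO lowered by the lactone carbonyl and two bromines and is most electrophilic at C6, the end of the vinylogous acceptor chain, while in 6 the CH(OTBS) carbon is the β-carbon of the ketene acetal and the only sterically open alkene terminus. The intermolecular [4+2] closure of the six-membered carbocycle (suprafacial on both partners) should therefore be strongly asynchronous: the CH(OTBS)–C6 bond leads, positive charge builds up on the C(OAr)2 carbon where two oxygen lone pairs stabilise it, and the C(OAr)2–C3 bond closes last to give 9. This orientation is the selectivity the step needs, because it puts the aryloxy carbon (future C1') next to C–Br (future C6') and the silyloxy carbon (future C2') next to C–H (future C3'); it is secured by two donors against one, by the shielding of the acetal carbon by two twisted ortho-disubstituted aryl groups, and by the general preference of 8 to bind donor-bearing carbons at C3. At the reaction temperature 9 should lose CO2 by retro-[4+2] to give 10, the diaryl ketal of a cyclohexadienone. Compound 10 can aromatise in one way only: one aryloxide, a good nucleofuge, ionises with help from the remaining oxygen to an arenium ion that loses the proton of the CH(OTBS) carbon, whereas OTBS cannot leave because no neighbouring carbon bears a hydrogen, and since both aryloxy groups are the same either departure gives 11. The stereocentres of 9 and 10 are erased, no metal or base meets the C–Br bonds, and any addition of released 2 to unreacted 6 should be reversible at this temperature.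

Step 7
Reactants: 11 tert-butyl[3,5-dibromo-2-(2,4-dibromo-6-methoxyphenoxy)phenoxy]dimethylsilane
Product: 12 3,5-dibromo-2-(2,4-dibromo-6-methoxyphenoxy)phenol (target)
Conditions: n-Bu4NF, AcOH (1:1), THF, 0 °C
Reagents that add atoms: none
Why: Fluoride-induced cleavage of an aryl silyl ether. The acetic acid buffer protonates the phenoxide as it forms, so a Smiles-type aryl migration between the two ortho oxygens has no chance. Methyl ether, diaryl ether and C–Br bonds are inert.

## Compound list

1 | vanillic acid (4-hydroxy-3-methoxybenzoic acid) | COc1cc(C(=O)O)ccc1O | starting material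
2 | 2,4-dibromo-6-methoxyphenol | COc1cc(Br)cc(Br)c1O | intermediate
3 | methyl dichloroacetate | COC(=O)C(Cl)Cl | starting material
4 | methyl 2,2-bis(2,4-dibromo-6-methoxyphenoxy)acetate | COC(=O)C(Oc1c(Br)cc(Br)cc1OC)Oc1c(Br)cc(Br)cc1OC | intermediate
5 | 2,2-bis(2,4-dibromo-6-methoxyphenoxy)acetaldehyde | O=CC(Oc1c(Br)cc(Br)cc1OC)Oc1c(Br)cc(Br)cc1OC | intermediate
6 | {[2,2-bis(2,4-dibromo-6-methoxyphenoxy)ethenyl]oxy}(tert-butyl)dimethylsilane | CC(C)(C)[Si](C)(C)OC=C(Oc1c(Br)cc(Br)cc1OC)Oc1c(Br)cc(Br)cc1OC | intermediate
7 | coumalic acid (2-oxo-2H-pyran-5-carboxylic acid) | O=C1C=CC(=CO1)C(=O)O | starting material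
8 | 3,5-dibromo-2H-pyran-2-one | O=C1OC=C(Br)C=C1Br | intermediate
9 | 4,7-dibromo-5,5-bis(2,4-dibromo-6-methoxyphenoxy)-6-[(tert-butyldimethylsilyl)oxy]-2-oxabicyclo[2.2.2]oct-7-en-3-one (racemic, endo/exo mixture, not isolated) | O=C1OC2C(O[Si](C)(C)C(C)(C)C)C(Oc3c(Br)cc(Br)cc3OC)(Oc4c(Br)cc(Br)cc4OC)C1(Br)C=C2Br | intermediate
10 | tert-butyl{[3,5-dibromo-6,6-bis(2,4-dibromo-6-methoxyphenoxy)cyclohexa-2,4-dien-1-yl]oxy}dimethylsilane (racemic, not isolated) | CC(C)(C)[Si](C)(C)OC1C=C(Br)C=C(Br)C1(Oc2c(Br)cc(Br)cc2OC)Oc3c(Br)cc(Br)cc3OC | intermediate
11 | tert-butyl[3,5-dibromo-2-(2,4-dibromo-6-methoxyphenoxy)phenoxy]dimethylsilane | COc1cc(Br)cc(Br)c1Oc1c(O[Si](C)(C)C(C)(C)C)cc(Br)cc1Br | intermediate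
12 | 3,5-dibromo-2-(2,4-dibromo-6-methoxyphenoxy)phenol (CNP0304934.0) | COc1cc(Br)cc(Br)c1Oc1c(O)cc(Br)cc1Br | target

## Step count and least certain steps

Total step count: 7. Longest linear sequence: 6 (steps 1, 2, 3, 4, 6, 7). Step 5 is a one-step convergent branch.

**Step 6 (key step).**
- Most likely failure: the second, very hindered C–C bond, between the C(OAr)2 carbon and the brominated C3 of 8, does not close. The first bond would then form reversibly while 8 decays thermally.
- Further risks: partial reversal of the orientation if the silyloxy donor outweighs the two electron-poor aryloxy donors, and slow loss of 6 by proton transfer from the released phenol.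
- Fallback (known chemistry, from 2 back to 12): the potassium salt of 2 is treated with 3,5-dibromo-2-fluorobenzaldehyde A1 (K2CO3, DMF, 90 °C), a nucleophilic aromatic substitution activated by the ortho-formyl group. This gives 3,5-dibromo-2-(2,4-dibromo-6-methoxyphenoxy)benzaldehyde F1. Baeyer–Villiger oxidation (m-CPBA, CH2Cl2) gives 3,5-dibromo-2-(2,4-dibromo-6-methoxyphenoxy)phenyl formate F2. Methanolysis (K2CO3, MeOH) then gives 12.

**Step 2.**
- Most likely failure: the reaction stalls after the first substitution, because the second phenoxide must reach a carbon that already carries a bulky aryloxy group and an ester. Prolonged heating would also allow O-methyl transfer from the ester to the phenoxide.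
- Fallback (from 2 back to 4): the two C–O bonds are made by different mechanisms. Alkylation of 2 with methyl bromoacetate (K2CO3, acetone) gives methyl 2-(2,4-dibromo-6-methoxyphenoxy)acetate F3. Radical bromination at the captodative C–H (NBS, dibenzoyl peroxide cat., PhCF3, reflux) gives racemic methyl 2-bromo-2-(2,4-dibromo-6-methoxyphenoxy)acetate F4. Silver-assisted ionisation to the oxocarbenium ion in the presence of 2 (Ag2O, CH2Cl2) then gives 4.

**Step 4.**
- Most likely failure: slow deprotonation of the α-C–H, which is buried between two ortho-disubstituted aryloxy groups. Silyl-triflate-induced ionisation of the diaryl acetal or self-condensation of the aldehyde could then take over.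
- Fallback (from 5 back to 12): acid-catalysed enol esterification (isopropenyl acetate, TsOH cat., reflux) gives 2,2-bis(2,4-dibromo-6-methoxyphenoxy)ethenyl acetate F5. Its weaker donor on the CH carbon should also sharpen the orientation of the cycloaddition. Reaction with 8 under the conditions of step 6 gives 3,5-dibromo-2-(2,4-dibromo-6-methoxyphenoxy)phenyl acetate F6. Methanolysis (K2CO3, MeOH, 0 °C) then gives 12.

**Step 3.**
- Most likely failure: collapse of the tetrahedral intermediate before the quench, leading to over-reduction, or hydration of the very electrophilic aldehyde on work-up.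
- Fallback (from 4 back to 5): complete reduction (LiBH4, THF) gives 2,2-bis(2,4-dibromo-6-methoxyphenoxy)ethanol F7. Swern oxidation under anhydrous conditions then gives 5, which is used directly in step 4.

## Further compounds

F1 | step 6 | 3,5-dibromo-2-(2,4-dibromo-6-methoxyphenoxy)benzaldehyde | COc1cc(Br)cc(Br)c1Oc1c(C=O)cc(Br)cc1Br
F2 | step 6 | 3,5-dibromo-2-(2,4-dibromo-6-methoxyphenoxy)phenyl formate | COc1cc(Br)cc(Br)c1Oc1c(OC=O)cc(Br)cc1Br
F3 | step 2 | methyl 2-(2,4-dibromo-6-methoxyphenoxy)acetate | COC(=O)COc1c(Br)cc(Br)cc1OC
F4 | step 2 | methyl 2-bromo-2-(2,4-dibromo-6-methoxyphenoxy)acetate (racemic) | COC(=O)C(Br)Oc1c(Br)cc(Br)cc1OC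
F5 | step 4 | 2,2-bis(2,4-dibromo-6-methoxyphenoxy)ethenyl acetate | CC(=O)OC=C(Oc1c(Br)cc(Br)cc1OC)Oc1c(Br)cc(Br)cc1OC
F6 | step 4 | 3,5-dibromo-2-(2,4-dibromo-6-methoxyphenoxy)phenyl acetate | COc1cc(Br)cc(Br)c1Oc1c(OC(C)=O)cc(Br)cc1Br
F7 | step 3 | 2,2-bis(2,4-dibromo-6-methoxyphenoxy)ethanol | OCC(Oc1c(Br)cc(Br)cc1OC)Oc1c(Br)cc(Br)cc1OC
A1 | alternative 1 | 3,5-dibromo-2-fluorobenzaldehyde | O=Cc1cc(Br)cc(Br)c1F
A2 | alternative 1 | 3,5-dibromo-2-(2,4-dibromo-6-methoxyphenoxy)benzaldehyde | COc1cc(Br)cc(Br)c1Oc1c(C=O)cc(Br)cc1Br
A3 | alternative 2 | 9H-xanthen-9-one | O=C1c2ccccc2Oc2ccccc12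
A4 | alternative 2 | 2,4,5,7-tetrabromo-9H-xanthen-9-one | O=C1c2cc(Br)cc(Br)c2Oc2c(Br)cc(Br)cc12
A5 | alternative 2 | 2,4,6,8-tetrabromo-11H-dibenzo[b,e][1,4]dioxepin-11-one | O=C1Oc2cc(Br)cc(Br)c2Oc2c(Br)cc(Br)cc12
A6 | alternative 3 | 3,5-dibromophenol | Oc1cc(Br)cc(Br)c1
A7 | alternative 3 | 3,5-dibromo-6-(2,4-dibromo-6-methoxyphenoxy)cyclohexa-2,4-dien-1-one (racemic) | COc1cc(Br)cc(Br)c1OC1C(=O)C=C(Br)C=C1Br
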